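## Retrosynthetic overview

1. The (2R,3R)-flavanonol is traced back to the (2S)-flavanone. O3 is added through the C3=C4 silyl enol ether from the face opposite ring B, and all silyl groups are removed in the last step.
2. The strategy rests on C2. It is a benzylic ether carbon between O1 and the electron-rich ring B, so in an open ring A aryl benzyl ether both C2–H bonds are activated toward a carbene placed at C3.
3. Ring C is the only ring built. It closes at C2–C3 by enantioselective dirhodium carbenoid C–H insertion of an ortho-(benzyloxy)aryl diazoketone. Rings A and B are bought.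
4. C4 and C3 are carried from the start as the acetyl group of phloroacetophenone, and detrifluoroacetylative diazo transfer turns it into the diazoketone. O1–C2 comes from a Mitsunobu coupling. No halogenation and no aryllithium is needed once alkenes and aryl silyl ethers are present.
5. Ring A: bis-silylation, O-prenylation and a Claisen–Cope relay put the prenyl group on C6 and free only O1. Ring B: resorcinol, two directed lithiations (geranyl, formyl), MOM to TBS exchange, reduction.

Key step: step 12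

Assumption: Rh2(PTTL)4 of the appropriate hand is taken to give the (2S)-flavanone in the key step; either catalyst enantiomer can be made from the corresponding tert-leucine.

Flavonoid numbering is used (O1, C2, C3, C4, C4a, C5 to C8, C8a; ring B primed). TBS = tert-butyldimethylsilyl, TES = triethylsilyl, MOM = methoxymethyl, geranyl = (2E)-3,7-dimethylocta-2,6-dienyl, prenyl = 3-methylbut-2-enyl.

## Route

**Step 1**
Reactants: 1 2,4,6-trihydroxyacetophenone
Product: 2 1-[2-hydroxy-4,6-bis(TBS-oxy)phenyl]ethanone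
Conditions: TBSCl (2.1 equiv), imidazole, DMF, 0 °C
Reagents that add atoms: tert-butyldimethylsilyl chloride, CC(C)(C)[Si](C)(C)Cl
Why: Selective O-silylation, in which the para hydroxyl and one of the two equivalent ortho hydroxyls react while the last one is held in a hydrogen bond to the acetyl oxygen and stays free.

**Step 2**
Reactants: 2 1-[2-hydroxy-4,6-bis(TBS-oxy)phenyl]ethanone; 3 3-methylbut-2-en-1-ol (prenol)
Product: 4 1-[2-(prenyloxy)-4,6-bis(TBS-oxy)phenyl]ethanone
Conditions: PPh3, DIAD, THF, 0 °C to rt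
Reagents that add atoms: none
Why: Mitsunobu etherification of the acidic ortho-acyl phenol with a primary allylic alcohol runs under neutral conditions, so the base-labile aryl silyl ethers are not touched.

**Step 3**
Reactants: 4 1-[2-(prenyloxy)-4,6-bis(TBS-oxy)phenyl]ethanone
Product: 7 1-[6-hydroxy-2,4-bis(TBS-oxy)-3-prenylphenyl]ethanone, via ortho-dienone 5 (not isolated), via para-dienone 6 (not isolated)
Conditions: N,N-diethylaniline, 200 °C, sealed tube, argon
Reagents that add atoms: none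
Why: Aromatic Claisen–Cope (para-Claisen) cascade, in which the first [3,3] shift puts a reverse-prenyl group on an ortho carbon, the second [3,3] shift carries it as a normal prenyl group to the para carbon between the two silyloxy groups (future C6), and tautomerisation frees only the phenol para to it (future O1).

**Step 4**
Reactants: 8 resorcinol
Product: 9 1,3-bis(methoxymethoxy)benzene
Conditions: MOMCl, i-Pr2NEt, CH2Cl2, 0 °C to rt
Reagents that add atoms: chloromethyl methyl ether, COCCl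
Why: Standard O-alkylation of both phenols installs two acetal groups that serve as directing groups for lithiation.

**Step 5**
Reactants: 9 1,3-bis(methoxymethoxy)benzene; 10 geranyl bromide
Product: 12 2-geranyl-1,3-bis(methoxymethoxy)benzene, via 2-lithio arene 11 (not isolated)
Conditions: n-BuLi, THF, 0 °C; CuI (10 mol %), 10, −78 °C to rt
Reagents that add atoms: none
Why: Directed ortho-metalation at the carbon between the two MOM ethers, then copper-assisted SN2 allylation at the unhindered primary carbon of the bromide, which keeps the E alkene.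

**Step 6**
Reactants: 12 2-geranyl-1,3-bis(methoxymethoxy)benzene
Product: 14 3-geranyl-2,4-bis(methoxymethoxy)benzaldehyde, via 4-lithio arene 13 (not isolated)
Conditions: s-BuLi, TMEDA, THF, −78 °C; DMF; H2O
Reagents that add atoms: N,N-dimethylformamide, CN(C)C=O
Why: Directed ortho-metalation next to a MOM ether and formylation with DMF, with benzylic-allylic deprotonation held back at −78 °C because the doubly ortho-flanked ArCH2 group keeps its C–H bonds close to the ring plane.

**Step 7**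
Reactants: 14 3-geranyl-2,4-bis(methoxymethoxy)benzaldehyde
Product: 15 3-geranyl-2,4-dihydroxybenzaldehyde
Conditions: aq HCl (3 M, cat.), MeOH, 50 °C, stopped at full conversion
Reagents that add atoms: none
Why: Acid-catalysed acetal exchange with methanol removes both MOM groups at the aldehyde oxidation level, where the phenols are deactivated and the product cannot form a quinone methide, and short exposure should spare the geranyl alkenes.

**Step 8**
Reactants: 15 3-geranyl-2,4-dihydroxybenzaldehyde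
Product: 16 3-geranyl-2,4-bis(TBS-oxy)benzaldehyde
Conditions: TBSOTf, 2,6-lutidine, CH2Cl2, 0 °C
Reagents that add atoms: tert-butyldimethylsilyl triflate, CC(C)(C)[Si](C)(C)OS(=O)(=O)C(F)(F)F
Why: O-silylation with the triflate is strong enough for the chelated and crowded 2-hydroxyl as well as the 4-hydroxyl.

**Step 9**
Reactants: 16 3-geranyl-2,4-bis(TBS-oxy)benzaldehyde
Product: 17 [3-geranyl-2,4-bis(TBS-oxy)phenyl]methanol
Conditions: i-Bu2AlH, CH2Cl2, −78 °C; aq potassium sodium tartrate
Reagents that add atoms: none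
Why: Hydride reduction of the aldehyde at −78 °C gives an aluminium alkoxide that is too poor a nucleophile to pull the neighbouring silyl group from the 2-oxygen.

**Step 10**
Reactants: 7 1-[6-hydroxy-2,4-bis(TBS-oxy)-3-prenylphenyl]ethanone; 17 [3-geranyl-2,4-bis(TBS-oxy)phenyl]methanol
Product: 18 1-{2-[3-geranyl-2,4-bis(TBS-oxy)benzyloxy]-4,6-bis(TBS-oxy)-5-prenylphenyl}ethanone
Conditions: PPh3, DIAD, toluene, 0 °C to rt; chromatography on Et3N-deactivated silica
Reagents that add atoms: none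
Why: Mitsunobu etherification forms O1–C2 under neutral conditions from the acidic ortho-acyl phenol and the activated primary benzylic alcohol, so the labile electron-rich benzylic halide need not be made.

**Step 11**
Reactants: 18 1-{2-[3-geranyl-2,4-bis(TBS-oxy)benzyloxy]-4,6-bis(TBS-oxy)-5-prenylphenyl}ethanone
Product: 20 2-diazo-1-{2-[3-geranyl-2,4-bis(TBS-oxy)benzyloxy]-4,6-bis(TBS-oxy)-5-prenylphenyl}ethanone, via trifluoroacetyl diketone 19 (not isolated)
Conditions: LiN(SiMe3)2, THF, −78 °C; CF3CO2CH2CF3; AcOH quench; then MsN3, Et3N, H2O (1 equiv), MeCN–CH2Cl2, rt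
Reagents that add atoms: methanesulfonyl azide, CS(=O)(=O)N=[N+]=[N-]; 2,2,2-trifluoroethyl trifluoroacetate, O=C(OCC(F)(F)F)C(F)(F)F (its atoms stand in 19 only)
Why: Detrifluoroacetylative diazo transfer (Regitz type), in which the kinetic enolate of the methyl ketone is trifluoroacetylated at once at −78 °C and the activated diketone takes the diazo group with loss of the trifluoroacetyl group, which avoids acyl activation of a doubly ortho-substituted benzoic acid.

**Step 12**
Reactants: 20 2-diazo-1-{2-[3-geranyl-2,4-bis(TBS-oxy)benzyloxy]-4,6-bis(TBS-oxy)-5-prenylphenyl}ethanone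
Product: 21 (2S)-5,7,2',4'-tetrakis(TBS-oxy)-3'-geranyl-6-prenylflavanone
Conditions: the appropriate enantiomer of Rh2(PTTL)4, dirhodium tetrakis[N-phthaloyl-tert-leucinate] (1 mol %), 4 Å MS, CH2Cl2, 0 °C to rt, slow addition of 20 at high dilution
Reagents that add atoms: none
Why: The catalyst expels N2 from 20 to give an electrophilic rhodium carbenoid at C3, which takes one benzylic C2–H bond through a concerted, asynchronous three-centre transition state with hydride-transfer character and releases the metal as C2–C3 forms. The closest known reaction type is the C–H insertion of ortho-alkoxyaryl diazoketones next to the ether oxygen under chiral dirhodium tetracarboxylates, which gives chroman-4-ones. Ring C closes as a six-membered ring by 1,6-insertion (C3, C4, C4a, C8a, O1, C2), because the atom at the five-ring distance is O1 itself and bears no hydrogen. C2 is set by the catalyst, whose phthalimide-walled pocket should let the carbenoid reach only the pro-S hydrogen of the OCH2 group, and insertion with retention gives (2S). The step needs insertion to win over attack of O1 on the carbenoid (oxonium ylide, then 1,2-shift of the benzyl group), over full hydride transfer with closure through the enolate oxygen, and over cyclopropanation. What secures this is that O1 is a weakly donating vinylogous ester oxygen, the C2–H bonds are made hydridic by O1 and by the 2',4'-disiloxy arene, O5 carries a silyl group with no C–H bond at insertion distance, the C6 prenyl alkene is held meta to C4a and cannot reach C3, and dilution suppresses bimolecular reaction with the alkenes.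

**Step 13**
Reactants: 21 (2S)-5,7,2',4'-tetrakis(TBS-oxy)-3'-geranyl-6-prenylflavanone
Product: 22 (2S)-4-(TES-oxy)-5,7,2',4'-tetrakis(TBS-oxy)-3'-geranyl-6-prenylflav-3-ene
Conditions: Et3N (3 equiv), then TESOTf (1.5 equiv), CH2Cl2, −78 to 0 °C; non-aqueous work-up
Reagents that add atoms: triethylsilyl triflate, CC[Si](CC)(CC)OS(=O)(=O)C(F)(F)F
Why: Soft enolisation, in which the silyl triflate activates the C4 carbonyl and the amine removes a C3 proton, so no free enolate forms that could expel O1 by retro-oxa-Michael reaction and racemise C2.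

**Step 14**
Reactants: 22 (2S)-4-(TES-oxy)-5,7,2',4'-tetrakis(TBS-oxy)-3'-geranyl-6-prenylflav-3-ene
Product: 24 (2R,3R)-3-(TES-oxy)-5,7,2',4'-tetrakis(TBS-oxy)-3'-geranyl-6-prenylflavanone, via siloxy epoxide 23 (not isolated)
Conditions: 2-(phenylsulfonyl)-3-(4-nitrophenyl)oxaziridine (1.2 equiv), acid-free CHCl3, rt to 40 °C
Reagents that add atoms: 2-(phenylsulfonyl)-3-(4-nitrophenyl)oxaziridine, O=S(=O)(c1ccccc1)N1OC1c1ccc([N+](=O)[O-])cc1
Why: Rubottom-type oxidation with an N-sulfonyloxaziridine, in which the electron-rich C3=C4 enol ether takes the oxygen atom faster than the isolated trisubstituted alkenes and from the face opposite ring B, after which the siloxy epoxide opens toward C4 and the TES group moves to O3, setting (3R) trans to ring B.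

**Step 15**
Reactants: 24 (2R,3R)-3-(TES-oxy)-5,7,2',4'-tetrakis(TBS-oxy)-3'-geranyl-6-prenylflavanone
Product: 25 (2R,3R)-3,5,7,2',4'-pentahydroxy-3'-geranyl-6-prenylflavanone (CNP0166115.1)
Conditions: Bu4NF–AcOH (1:1, 6 equiv), THF, 0 °C to rt
Reagents that add atoms: none
Why: Fluoride-induced Si–O cleavage under acetic acid buffering keeps the phenols protonated, so ring opening at O1–C2, epimerisation at C3 and acid-induced chroman formation from the ortho-prenyl phenols are all avoided.

## Compound list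

1 | 2,4,6-trihydroxyacetophenone | CC(=O)c1c(O)cc(O)cc1O | starting material
2 | 1-[2-hydroxy-4,6-bis(TBS-oxy)phenyl]ethanone | CC(=O)c1c(O)cc(O[Si](C)(C)C(C)(C)C)cc1O[Si](C)(C)C(C)(C)C | intermediate
3 | 3-methylbut-2-en-1-ol | CC(C)=CCO | starting material
4 | 1-[2-(prenyloxy)-4,6-bis(TBS-oxy)phenyl]ethanone | CC(=O)c1c(OCC=C(C)C)cc(O[Si](C)(C)C(C)(C)C)cc1O[Si](C)(C)C(C)(C)C | intermediate
5 | 2-acetyl-3,5-bis(TBS-oxy)-6-(2-methylbut-3-en-2-yl)cyclohexa-2,4-dien-1-one (racemic, not isolated) | CC(=O)C1=C(O[Si](C)(C)C(C)(C)C)C=C(O[Si](C)(C)C(C)(C)C)C(C(C)(C)C=C)C1=O | intermediate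
6 | 2-acetyl-3,5-bis(TBS-oxy)-4-prenylcyclohexa-2,5-dien-1-one (not isolated) | CC(=O)C1=C(O[Si](C)(C)C(C)(C)C)C(CC=C(C)C)C(O[Si](C)(C)C(C)(C)C)=CC1=O | intermediate
7 | 1-[6-hydroxy-2,4-bis(TBS-oxy)-3-prenylphenyl]ethanone | CC(=O)c1c(O)cc(O[Si](C)(C)C(C)(C)C)c(CC=C(C)C)c1O[Si](C)(C)C(C)(C)C | intermediate
8 | resorcinol | Oc1cccc(O)c1 | starting material
9 | 1,3-bis(methoxymethoxy)benzene | COCOc1cccc(OCOC)c1 | intermediate
10 | geranyl bromide | CC(C)=CCC/C(C)=C/CBr | starting material
11 | 2-lithio-1,3-bis(methoxymethoxy)benzene (not isolated) | [Li]c1c(OCOC)cccc1OCOC | intermediate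
12 | 2-geranyl-1,3-bis(methoxymethoxy)benzene | CC(C)=CCC/C(C)=C/Cc1c(OCOC)cccc1OCOC | intermediate
13 | 2-geranyl-4-lithio-1,3-bis(methoxymethoxy)benzene (not isolated) | CC(C)=CCC/C(C)=C/Cc1c(OCOC)ccc([Li])c1OCOC | intermediate
14 | 3-geranyl-2,4-bis(methoxymethoxy)benzaldehyde | CC(C)=CCC/C(C)=C/Cc1c(OCOC)ccc(C=O)c1OCOC | intermediate
15 | 3-geranyl-2,4-dihydroxybenzaldehyde | CC(C)=CCC/C(C)=C/Cc1c(O)ccc(C=O)c1O | intermediate
16 | 3-geranyl-2,4-bis(TBS-oxy)benzaldehyde | CC(C)=CCC/C(C)=C/Cc1c(O[Si](C)(C)C(C)(C)C)ccc(C=O)c1O[Si](C)(C)C(C)(C)C | intermediate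
17 | [3-geranyl-2,4-bis(TBS-oxy)phenyl]methanol | CC(C)=CCC/C(C)=C/Cc1c(O[Si](C)(C)C(C)(C)C)ccc(CO)c1O[Si](C)(C)C(C)(C)C | intermediate
18 | 1-{2-[3-geranyl-2,4-bis(TBS-oxy)benzyloxy]-4,6-bis(TBS-oxy)-5-prenylphenyl}ethanone | CC(C)=CCC/C(C)=C/Cc1c(O[Si](C)(C)C(C)(C)C)ccc(COc2cc(O[Si](C)(C)C(C)(C)C)c(CC=C(C)C)c(O[Si](C)(C)C(C)(C)C)c2C(C)=O)c1O[Si](C)(C)C(C)(C)C | intermediate
19 | 4,4,4-trifluoro-1-{2-[3-geranyl-2,4-bis(TBS-oxy)benzyloxy]-4,6-bis(TBS-oxy)-5-prenylphenyl}butane-1,3-dione (not isolated) | CC(C)=CCC/C(C)=C/Cc1c(O[Si](C)(C)C(C)(C)C)ccc(COc2cc(O[Si](C)(C)C(C)(C)C)c(CC=C(C)C)c(O[Si](C)(C)C(C)(C)C)c2C(=O)CC(=O)C(F)(F)F)c1O[Si](C)(C)C(C)(C)C | intermediate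
20 | 2-diazo-1-{2-[3-geranyl-2,4-bis(TBS-oxy)benzyloxy]-4,6-bis(TBS-oxy)-5-prenylphenyl}ethanone | CC(C)=CCC/C(C)=C/Cc1c(O[Si](C)(C)C(C)(C)C)ccc(COc2cc(O[Si](C)(C)C(C)(C)C)c(CC=C(C)C)c(O[Si](C)(C)C(C)(C)C)c2C(=O)C=[N+]=[N-])c1O[Si](C)(C)C(C)(C)C | intermediate
21 | (2S)-5,7,2',4'-tetrakis(TBS-oxy)-3'-geranyl-6-prenylflavanone | CC(C)=CCC/C(C)=C/Cc1c(O[Si](C)(C)C(C)(C)C)ccc([C@H]2Oc3cc(O[Si](C)(C)C(C)(C)C)c(CC=C(C)C)c(O[Si](C)(C)C(C)(C)C)c3C(=O)C2)c1O[Si](C)(C)C(C)(C)C | intermediate
22 | (2S)-4-(TES-oxy)-5,7,2',4'-tetrakis(TBS-oxy)-3'-geranyl-6-prenylflav-3-ene | CC(C)=CCC/C(C)=C/Cc1c(O[Si](C)(C)C(C)(C)C)ccc([C@H]2Oc3cc(O[Si](C)(C)C(C)(C)C)c(CC=C(C)C)c(O[Si](C)(C)C(C)(C)C)c3C(O[Si](CC)(CC)CC)=C2)c1O[Si](C)(C)C(C)(C)C | intermediate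
23 | (2R,3R,4R)-3,4-epoxy-4-(TES-oxy)-5,7,2',4'-tetrakis(TBS-oxy)-3'-geranyl-6-prenylflavan, epoxide oxygen anti to ring B (not isolated) | CC(C)=CCC/C(C)=C/Cc1c(O[Si](C)(C)C(C)(C)C)ccc([C@H]2Oc3cc(O[Si](C)(C)C(C)(C)C)c(CC=C(C)C)c(O[Si](C)(C)C(C)(C)C)c3[C@]4(O[Si](CC)(CC)CC)O[C@H]24)c1O[Si](C)(C)C(C)(C)C | intermediate
24 | (2R,3R)-3-(TES-oxy)-5,7,2',4'-tetrakis(TBS-oxy)-3'-geranyl-6-prenylflavanone | CC(C)=CCC/C(C)=C/Cc1c(O[Si](C)(C)C(C)(C)C)ccc([C@H]2Oc3cc(O[Si](C)(C)C(C)(C)C)c(CC=C(C)C)c(O[Si](C)(C)C(C)(C)C)c3C(=O)[C@@H]2O[Si](CC)(CC)CC)c1O[Si](C)(C)C(C)(C)C | intermediate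
25 | (2R,3R)-3,5,7,2',4'-pentahydroxy-3'-geranyl-6-prenylflavanone | CC(C)=CCC/C(C)=C/Cc1c(O)ccc([C@H]2Oc3cc(O)c(CC=C(C)C)c(O)c3C(=O)[C@@H]2O)c1O | target

## Step count

Total step count: 15.
Longest linear sequence: 12 steps (steps 4 to 15, from resorcinol).

## Steps most likely to fail

**1. Step 12.**
- What may go wrong: the lone pair of O1 captures the carbenoid and the benzyl group then undergoes a 1,2-shift. Hydride transfer may go to completion, with closure through the enolate oxygen. The catalyst may discriminate the two enantiotopic hydrogens only weakly.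
- Fallback (from 7 and 16, back at 21): ring C is closed at O1–C2 instead, and the enantiomers are separated by a catalytic reduction.
- Phenol 7 is converted into its dianion (LiN(SiMe3)2, 2.2 equiv, THF, −78 °C) and added to aldehyde 16 to give the racemic β-hydroxy ketone F1.
- An intramolecular Mitsunobu etherification (PPh3, DIAD, toluene, 0 °C) gives the racemic flavanone F2.
- Kinetic resolution follows by asymmetric transfer hydrogenation with RuCl[(S,S)-TsDPEN](p-cymene) or its enantiomer, whichever reduces the (2R)-ketone faster (HCO2H–Et3N, CH2Cl2, rt, run to about half conversion).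
- This turns the (2R)-enantiomer into the (2R,4R)-cis-flavan-4-ol F3. The untouched ketone, separated by chromatography, is 21.

**2. Step 3.**
- What may go wrong: the ortho-dienone tautomerises before the Cope shift, which leaves a reverse-prenyl group on the ortho carbon. Isoprene may be lost thermally from the ether, or silyl groups may scramble at 200 °C.
- Fallback (from 1 and 17, back at 18): the sigmatropic relay is replaced by direct C-prenylation, and the three hydroxyls are told apart by their graded reactivity (O7 before O1 before the chelated, prenyl-flanked O5).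
- Compound 1 is C-alkylated with prenyl bromide (CC(C)=CCBr, aq KOH, 0 °C to rt) to give 3-prenylphloroacetophenone F4.
- One equivalent of TBSCl (imidazole, DMF, −20 °C) gives the 4-O-TBS ether F5.
- Mitsunobu coupling with 17 (PPh3, DIAD, toluene) takes place at the less hindered ortho hydroxyl and gives the benzyl ether with free O5–H F6.
- TBSOTf and 2,6-lutidine (CH2Cl2, 0 °C) silylate the last hydroxyl to give 18.

**3. Step 14.**
- What may go wrong: oxygen transfer to the crowded enol ether is slow. This leaves time for epoxidation of the side-chain alkenes or for hydrolysis back to the ketone.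
- Fallback (from 22, back at 25): the C3–O bond is made with an N=O electrophile instead of an oxygen-atom donor.
- Compound 22 and nitrosobenzene undergo an O-selective nitroso aldol reaction (TESOTf, 10 mol %, CH2Cl2, −78 °C) anti to ring B, giving after work-up the 3-(N-phenylaminooxy) ketone F7.
- N–O cleavage (CuSO4, 30 mol %, MeOH–THF, 0 °C) gives the 3-hydroxy tetrasilyl ether F8.
- The conditions of step 15 convert F8 into 25.

## Further compounds

F1 | step 12 | rac-3-hydroxy-1-[6-hydroxy-2,4-bis(TBS-oxy)-3-prenylphenyl]-3-[3-geranyl-2,4-bis(TBS-oxy)phenyl]propan-1-one | CC(C)=CCC/C(C)=C/Cc1c(O[Si](C)(C)C(C)(C)C)ccc(C(O)CC(=O)c2c(O)cc(O[Si](C)(C)C(C)(C)C)c(CC=C(C)C)c2O[Si](C)(C)C(C)(C)C)c1O[Si](C)(C)C(C)(C)C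
F2 | step 12 | rac-5,7,2',4'-tetrakis(TBS-oxy)-3'-geranyl-6-prenylflavanone | CC(C)=CCC/C(C)=C/Cc1c(O[Si](C)(C)C(C)(C)C)ccc(C2Oc3cc(O[Si](C)(C)C(C)(C)C)c(CC=C(C)C)c(O[Si](C)(C)C(C)(C)C)c3C(=O)C2)c1O[Si](C)(C)C(C)(C)C
F3 | step 12 | (2R,4R)-5,7,2',4'-tetrakis(TBS-oxy)-3'-geranyl-6-prenylflavan-4-ol | CC(C)=CCC/C(C)=C/Cc1c(O[Si](C)(C)C(C)(C)C)ccc([C@@H]2Oc3cc(O[Si](C)(C)C(C)(C)C)c(CC=C(C)C)c(O[Si](C)(C)C(C)(C)C)c3[C@H](O)C2)c1O[Si](C)(C)C(C)(C)C
F4 | step 3 | 1-(2,4,6-trihydroxy-3-prenylphenyl)ethanone | CC(=O)c1c(O)cc(O)c(CC=C(C)C)c1O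
F5 | step 3 | 1-[2,6-dihydroxy-4-(TBS-oxy)-3-prenylphenyl]ethanone | CC(=O)c1c(O)cc(O[Si](C)(C)C(C)(C)C)c(CC=C(C)C)c1O
F6 | step 3 | 1-{2-[3-geranyl-2,4-bis(TBS-oxy)benzyloxy]-6-hydroxy-4-(TBS-oxy)-5-prenylphenyl}ethanone | CC(C)=CCC/C(C)=C/Cc1c(O[Si](C)(C)C(C)(C)C)ccc(COc2cc(O[Si](C)(C)C(C)(C)C)c(CC=C(C)C)c(O)c2C(C)=O)c1O[Si](C)(C)C(C)(C)C
F7 | step 14 | (2R,3R)-3-(N-phenylaminooxy)-5,7,2',4'-tetrakis(TBS-oxy)-3'-geranyl-6-prenylflavanone | CC(C)=CCC/C(C)=C/Cc1c(O[Si](C)(C)C(C)(C)C)ccc([C@H]2Oc3cc(O[Si](C)(C)C(C)(C)C)c(CC=C(C)C)c(O[Si](C)(C)C(C)(C)C)c3C(=O)[C@@H]2ONc4ccccc4)c1O[Si](C)(C)C(C)(C)C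
F8 | step 14 | (2R,3R)-3-hydroxy-5,7,2',4'-tetrakis(TBS-oxy)-3'-geranyl-6-prenylflavanone | CC(C)=CCC/C(C)=C/Cc1c(O[Si](C)(C)C(C)(C)C)ccc([C@H]2Oc3cc(O[Si](C)(C)C(C)(C)C)c(CC=C(C)C)c(O[Si](C)(C)C(C)(C)C)c3C(=O)[C@@H]2O)c1O[Si](C)(C)C(C)(C)C
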